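**Retrosynthetic overview**

- Lignan numbering is used: C7 carries the guaiacyl (4-hydroxy-3-methoxyphenyl) group, C8 is the carbinol carbon, C9 its CH2O arm; C7' carries the veratryl (3,4-dimethoxyphenyl) group, C8' is the ring-fusion CH, C9' its CH2O arm. The strategy rests on the fusion bond C8–C8': it joins the carbinol carbon C8 to C8', whose neighbour C7' bears the cation-stabilising veratryl group. Ring A (O–C7–C8–C8'–C9') and ring B (O–C7'–C8'–C8–C9) therefore both unfold to a C8 ketone, a C8'=C7' styrene and the C9 oxygen.
- The target comes from its phenol silyl ether. That bicycle is disconnected at C8–C8' (ring A, closed first) and C7'–O (ring B, closed second) in one Lewis-acid ketone–styrene Prins bicyclisation of an acyclic ketone.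
- The ketone comes from a Weinreb amide and an alkoxymethyllithium (C8–C9 bond), followed by exchange of the acetal on the C9 oxygen for a triethylsilyl group.
- The Weinreb amide comes from a resolved (R)-mandelate ester, etherified with (E)-3,4-dimethoxycinnamyl bromide and Ag2O (C7–O–C9'). C7 is the only stereocentre carried in; C8, C8' and C7' are set in the key step.

Key step: step 12

Assumption: the lipase of step 5 is taken to acetylate the (S)-enantiomer of the mandelate faster, as it does with simpler methyl mandelates, so the recovered alcohol is (R).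
Remark: the phenol is carried as its triisopropylsilyl ether, because an aryl ester would not survive the magnesium amide of step 7 or the organolithium of step 9; fluoride removes it at the end.

**Route**

Step 1
Reactants: 1 methyl (E)-3-(3,4-dimethoxyphenyl)prop-2-enoate
Product: 2 (E)-3-(3,4-dimethoxyphenyl)prop-2-en-1-ol
Conditions: i-Bu2AlH (2.5 equiv), CH2Cl2, −78 to 0 °C
Reagents that add atoms: none
Why: Hydride 1,2-reduction of the conjugated ester at low temperature gives the allylic alcohol and leaves the (E)-alkene untouched.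

Step 2
Reactants: 2 (E)-3-(3,4-dimethoxyphenyl)prop-2-en-1-ol
Product: 3 (E)-4-(3-bromoprop-1-enyl)-1,2-dimethoxybenzene
Conditions: PBr3 (0.4 equiv), Et2O, 0 °C; used crude at once
Reagents that add atoms: phosphorus tribromide, BrP(Br)Br
Why: Conversion of the allylic alcohol into the bromide by displacement of its phosphite ester keeps the conjugated (E)-geometry; the electron-rich bromide ionises easily and is therefore not stored.

Step 3
Reactants: 4 racemic 2-hydroxy-2-(4-hydroxy-3-methoxyphenyl)acetic acid
Product: 5 methyl (±)-2-hydroxy-2-(4-hydroxy-3-methoxyphenyl)acetate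
Conditions: MeOH, H2SO4 (cat.), rt
Reagents that add atoms: methanol, CO
Why: Fischer esterification; the benzylic carbinol next to the ester is deactivated towards acid solvolysis, so the phenol and the secondary alcohol are kept.

Step 4
Reactants: 5 methyl (±)-2-hydroxy-2-(4-hydroxy-3-methoxyphenyl)acetate
Product: 6 methyl (±)-2-hydroxy-2-(3-methoxy-4-triisopropylsilyloxyphenyl)acetate
Conditions: TIPSCl (1.1 equiv), imidazole (2.2 equiv), DMF, 0 °C to rt
Reagents that add atoms: chlorotriisopropylsilane, CC(C)[Si](Cl)(C(C)C)C(C)C
Why: Silyl ether formation selective for the phenol, because the bulky chlorosilane with imidazole does not react with the hindered, electron-poor alcohol of the α-hydroxy ester.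

Step 5
Reactants: 6 methyl (±)-2-hydroxy-2-(3-methoxy-4-triisopropylsilyloxyphenyl)acetate
Product: 7 methyl (R)-2-hydroxy-2-(3-methoxy-4-triisopropylsilyloxyphenyl)acetate
Conditions: immobilised Burkholderia cepacia lipase, vinyl acetate (3 equiv), t-BuOMe, 35 °C, stopped a little beyond half conversion; chromatography
Reagents that add atoms: none
Why: Enzymatic kinetic resolution by lipase-catalysed transesterification: the (S)-alcohol should be acetylated faster, so that past half conversion the unreacted (R)-alcohol, whose carbinol carbon becomes C7, is left in high enantiomeric purity and is separated from the (S)-acetate.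

Step 6
Reactants: 7 methyl (R)-2-hydroxy-2-(3-methoxy-4-triisopropylsilyloxyphenyl)acetate and 3 (E)-4-(3-bromoprop-1-enyl)-1,2-dimethoxybenzene
Product: 8 methyl (R)-2-[(E)-3-(3,4-dimethoxyphenyl)allyloxy]-2-(3-methoxy-4-triisopropylsilyloxyphenyl)acetate
Conditions: Ag2O (2 equiv), 3 (1.5 equiv), 4 Å molecular sieves, CH2Cl2, rt, dark
Reagents that add atoms: none
Why: Ag2O-mediated O-alkylation (Williamson-type etherification under non-basic conditions), the established way to etherify α-hydroxy esters without racemisation; the silver-assisted allylic bromide reacts at its unsubstituted terminus and keeps the conjugated (E)-alkene.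

Step 7
Reactants: 8 methyl (R)-2-[(E)-3-(3,4-dimethoxyphenyl)allyloxy]-2-(3-methoxy-4-triisopropylsilyloxyphenyl)acetate
Product: 9 (R)-2-[(E)-3-(3,4-dimethoxyphenyl)allyloxy]-N-methoxy-2-(3-methoxy-4-triisopropylsilyloxyphenyl)-N-methylacetamide
Conditions: MeNHOMe·HCl (2 equiv), i-PrMgCl (4 equiv), THF, −20 °C
Reagents that add atoms: N,O-dimethylhydroxylamine hydrochloride, CNOC.Cl
Why: Weinreb amide formation by aminolysis of the methyl ester with the magnesium amide made in the flask, at a temperature where this weakly basic amide should not epimerise the α-alkoxy centre.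

Step 8
Reactants: 10 (tributylstannyl)methanol
Product: 11 tributyl[(1-ethoxyethoxy)methyl]stannane
Conditions: ethyl vinyl ether (3 equiv), PPTS (5 mol %), CH2Cl2, 0 °C to rt
Reagents that add atoms: ethyl vinyl ether, C=COCC
Why: Acid-catalysed addition of the alcohol to the enol ether gives the mixed acetal (ethoxyethyl protection).

Step 9
Reactants: 9 (R)-2-[(E)-3-(3,4-dimethoxyphenyl)allyloxy]-N-methoxy-2-(3-methoxy-4-triisopropylsilyloxyphenyl)-N-methylacetamide and 11 tributyl[(1-ethoxyethoxy)methyl]stannane
Product: 13 (1R)-1-[(E)-3-(3,4-dimethoxyphenyl)allyloxy]-3-(1-ethoxyethoxy)-1-(3-methoxy-4-triisopropylsilyloxyphenyl)propan-2-one, via (1-ethoxyethoxy)methyllithium 12 (not isolated)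
Conditions: 11 (2.1 equiv), n-BuLi (2.0 equiv), THF, −78 °C, 10 min; then 9, THF, −78 °C
Reagents that add atoms: none
Why: Tin–lithium exchange gives the α-alkoxymethyllithium, whose addition to the Weinreb amide stops at the chelated tetrahedral adduct and gives the ketone (C8–C9 bond) on work-up; at −78 °C addition should be faster than deprotonation at C7, and the acetal centre makes the product a pair of epimers that converge in step 10.

Step 10
Reactants: 13 (1R)-1-[(E)-3-(3,4-dimethoxyphenyl)allyloxy]-3-(1-ethoxyethoxy)-1-(3-methoxy-4-triisopropylsilyloxyphenyl)propan-2-one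
Product: 14 (R)-1-[(E)-3-(3,4-dimethoxyphenyl)allyloxy]-3-hydroxy-1-(3-methoxy-4-triisopropylsilyloxyphenyl)propan-2-one
Conditions: PPTS (0.2 equiv), MeOH, 0 °C to rt
Reagents that add atoms: none
Why: Acid-catalysed transacetalisation with methanol removes the ethoxyethyl group under conditions too mild to ionise the cinnamyl ether, to cleave the aryl silyl ether or to enolise the ketone.

Step 11
Reactants: 14 (R)-1-[(E)-3-(3,4-dimethoxyphenyl)allyloxy]-3-hydroxy-1-(3-methoxy-4-triisopropylsilyloxyphenyl)propan-2-one
Product: 15 (R)-1-[(E)-3-(3,4-dimethoxyphenyl)allyloxy]-1-(3-methoxy-4-triisopropylsilyloxyphenyl)-3-(triethylsilyloxy)propan-2-one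
Conditions: TESCl (1.2 equiv), imidazole (2 equiv), CH2Cl2, 0 °C
Reagents that add atoms: chlorotriethylsilane, CC[Si](Cl)(CC)CC
Why: Silylation of the primary alcohol with a chlorosilane and imidazole, a base too weak to epimerise C7; the silyl ether blocks hemiketal and enediol chemistry of the hydroxy ketone and is the latent nucleophile of the next step.

Step 12
Reactants: 15 (R)-1-[(E)-3-(3,4-dimethoxyphenyl)allyloxy]-1-(3-methoxy-4-triisopropylsilyloxyphenyl)-3-(triethylsilyloxy)propan-2-one
Product: 16 (1S,3aS,4R,6aR)-1-(3,4-dimethoxyphenyl)-4-(3-methoxy-4-triisopropylsilyloxyphenyl)tetrahydro-1H,3H-furo[3,4-c]furan-3a(4H)-ol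
Conditions: BF3·OEt2 (1.5 equiv), CH2Cl2 (0.02 M), −78 to −40 °C
Reagents that add atoms: none
Why: Proposed new method: BF3 bound to the carbonyl oxygen of the doubly α-oxygenated C8 ketone lets the electron-rich (E)-styrene attack through C8', which forms C8–C8' and closes ring A in a 5-exo-trig Prins-type addition and leaves a veratryl-stabilised cation at C7'; the oxygen of the C9 silyl ether then adds to this cation and closes ring B as a five-membered oxonium ion (a cation capture, formally endo to the former alkene), and the Et3Si group leaves as Et3SiF. The closest known reaction types are Lewis-acid Prins bicyclisations of aldehydes with alkenols and Lewis-acid cyclisations of ketones onto tethered styrenes that pass through the same γ-oxido benzylic cation; a ketone as the Prins acceptor combined with capture by a silyl ether oxygen has not been shown. C8 should be set relative to C7 in an envelope transition state that keeps the aryl group on C7 pseudo-equatorial and turns the bulky CH2OSiEt3 arm away from it, so that the smaller boron-bound oxygen ends cis to the aryl group. C8' is fixed by ring strain, since only the adduct with C7' and the C9 arm on the same face of ring A can close the cis-fused ring B, while the other adduct can revert by retro-Prins cleavage; C7' is set in the capture, where the veratryl group should take the convex face. The step needs attack at C8' (secured by the veratryl group on C7'), carbonyl addition ahead of ionisation of the cinnamyl C9'–O bond and of enolisation towards C7 (favoured by the electrophilic ketone flanked by two oxygens, a monodentate Lewis acid and −78 °C), and capture by the C9 oxygen ahead of proton loss from C8' (favoured by the five-membered ring).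

Step 13
Reactants: 16 (1S,3aS,4R,6aR)-1-(3,4-dimethoxyphenyl)-4-(3-methoxy-4-triisopropylsilyloxyphenyl)tetrahydro-1H,3H-furo[3,4-c]furan-3a(4H)-ol
Product: 17 (1S,3aS,4R,6aR)-1-(3,4-dimethoxyphenyl)-4-(4-hydroxy-3-methoxyphenyl)tetrahydro-1H,3H-furo[3,4-c]furan-3a(4H)-ol
Conditions: TBAF (1.1 equiv), THF, 0 °C
Reagents that add atoms: none
Why: Fluoride-mediated cleavage of the aryl silyl ether, which leaves the benzylic ethers, the tertiary alcohol and all four stereocentres untouched.

**Compound list**

1 | methyl (E)-3-(3,4-dimethoxyphenyl)prop-2-enoate (methyl 3,4-dimethoxycinnamate) | COC(=O)/C=C/c1ccc(OC)c(OC)c1 | starting material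
2 | (E)-3-(3,4-dimethoxyphenyl)prop-2-en-1-ol | OC/C=C/c1ccc(OC)c(OC)c1 | intermediate
3 | (E)-4-(3-bromoprop-1-enyl)-1,2-dimethoxybenzene (3,4-dimethoxycinnamyl bromide) | BrC/C=C/c1ccc(OC)c(OC)c1 | intermediate
4 | racemic 2-hydroxy-2-(4-hydroxy-3-methoxyphenyl)acetic acid (4-hydroxy-3-methoxymandelic acid) | COc1cc(C(O)C(=O)O)ccc1O | starting material
5 | methyl (±)-2-hydroxy-2-(4-hydroxy-3-methoxyphenyl)acetate | COc1cc(C(O)C(=O)OC)ccc1O | intermediate
6 | methyl (±)-2-hydroxy-2-(3-methoxy-4-triisopropylsilyloxyphenyl)acetate | COc1cc(C(O)C(=O)OC)ccc1O[Si](C(C)C)(C(C)C)C(C)C | intermediate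
7 | methyl (R)-2-hydroxy-2-(3-methoxy-4-triisopropylsilyloxyphenyl)acetate | COc1cc([C@H](C(=O)OC)O)ccc1O[Si](C(C)C)(C(C)C)C(C)C | intermediate
8 | methyl (R)-2-[(E)-3-(3,4-dimethoxyphenyl)allyloxy]-2-(3-methoxy-4-triisopropylsilyloxyphenyl)acetate | COc1cc([C@H](C(=O)OC)OC/C=C/c2ccc(OC)c(OC)c2)ccc1O[Si](C(C)C)(C(C)C)C(C)C | intermediate
9 | (R)-2-[(E)-3-(3,4-dimethoxyphenyl)allyloxy]-N-methoxy-2-(3-methoxy-4-triisopropylsilyloxyphenyl)-N-methylacetamide | COc1cc([C@H](C(=O)N(C)OC)OC/C=C/c2ccc(OC)c(OC)c2)ccc1O[Si](C(C)C)(C(C)C)C(C)C | intermediate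
10 | (tributylstannyl)methanol | CCCC[Sn](CCCC)(CCCC)CO | starting material
11 | tributyl[(1-ethoxyethoxy)methyl]stannane (racemic at the acetal carbon) | CCCC[Sn](CCCC)(CCCC)COC(C)OCC | intermediate
12 | (1-ethoxyethoxy)methyllithium (formed and used in the flask) | [Li]COC(C)OCC | intermediate
13 | (1R)-1-[(E)-3-(3,4-dimethoxyphenyl)allyloxy]-3-(1-ethoxyethoxy)-1-(3-methoxy-4-triisopropylsilyloxyphenyl)propan-2-one (both epimers at the acetal carbon) | COc1cc([C@H](C(=O)COC(C)OCC)OC/C=C/c2ccc(OC)c(OC)c2)ccc1O[Si](C(C)C)(C(C)C)C(C)C | intermediate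
14 | (R)-1-[(E)-3-(3,4-dimethoxyphenyl)allyloxy]-3-hydroxy-1-(3-methoxy-4-triisopropylsilyloxyphenyl)propan-2-one | COc1cc([C@H](C(=O)CO)OC/C=C/c2ccc(OC)c(OC)c2)ccc1O[Si](C(C)C)(C(C)C)C(C)C | intermediate
15 | (R)-1-[(E)-3-(3,4-dimethoxyphenyl)allyloxy]-1-(3-methoxy-4-triisopropylsilyloxyphenyl)-3-(triethylsilyloxy)propan-2-one (key-step precursor) | COc1cc([C@H](C(=O)CO[Si](CC)(CC)CC)OC/C=C/c2ccc(OC)c(OC)c2)ccc1O[Si](C(C)C)(C(C)C)C(C)C | intermediate
16 | (1S,3aS,4R,6aR)-1-(3,4-dimethoxyphenyl)-4-(3-methoxy-4-triisopropylsilyloxyphenyl)tetrahydro-1H,3H-furo[3,4-c]furan-3a(4H)-ol (lignan numbering 7R,8S,7'S,8'R; key-step product) | COc1cc([C@H]2OC[C@@H]3[C@@H](c4ccc(OC)c(OC)c4)OC[C@]23O)ccc1O[Si](C(C)C)(C(C)C)C(C)C | intermediate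
17 | (1S,3aS,4R,6aR)-1-(3,4-dimethoxyphenyl)-4-(4-hydroxy-3-methoxyphenyl)tetrahydro-1H,3H-furo[3,4-c]furan-3a(4H)-ol (lignan numbering 7R,8S,7'S,8'R) | COc1cc([C@H]2OC[C@@H]3[C@@H](c4ccc(OC)c(OC)c4)OC[C@]23O)ccc1O | target

**Step count and risks**

Total step count: 13. Longest linear sequence: 10 steps (steps 3 to 7 and 9 to 13, from 4 to 17).

Steps most likely to fail:

1. Step 12 (Proposed new method). Ionisation of the cinnamyl C9'–O bond or enolisation towards C7 may outrun C8–C8' bond formation. The γ-oxido cation may lose a proton or collapse towards an oxetane in place of being captured by the C9 oxygen. Ring A may also close with the opposite configuration at C8. The fallback uses known radical and oxidative chemistry and closes the two rings in separate operations; it sets out from 15. SmI2 with t-BuOH in THF at −78 °C should close ring A by 5-exo ketyl–olefin cyclisation (C8–C8' bond), with the hydroxyl and the C7 aryl group both trans to the new benzyl arm, as is usual for such cyclisations. This gives (2R,3S,4S)-4-(3,4-dimethoxybenzyl)-2-(3-methoxy-4-triisopropylsilyloxyphenyl)-3-[(triethylsilyloxy)methyl]tetrahydrofuran-3-ol F1. PPTS in methanol removes the triethylsilyl group and gives (2R,3S,4S)-4-(3,4-dimethoxybenzyl)-3-(hydroxymethyl)-2-(3-methoxy-4-triisopropylsilyloxyphenyl)tetrahydrofuran-3-ol F2. DDQ in CH2Cl2 at 0 °C then oxidises the electron-rich benzylic CH2 (C7') and the C9 hydroxyl captures the cation (dehydrogenative etherification). This closes ring B and comes back to the route at 16.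

2. Step 6. Silver-assisted ionisation of the very electron-rich allylic bromide may lead to its self-condensation or decomposition faster than to O-alkylation of the poorly nucleophilic hydroxy ester. The fallback sets out from 7. Allyl bromide and Ag2O (CH2Cl2, rt) give methyl (R)-2-(allyloxy)-2-(3-methoxy-4-triisopropylsilyloxyphenyl)acetate F3. Cross-metathesis with 3,4-dimethoxystyrene (second-generation Grubbs catalyst, CH2Cl2, 40 °C) installs the aryl group with (E)-selectivity and comes back at 8. Steps 1 and 2 are then not needed.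

3. Step 5. The lipase may discriminate poorly between the enantiomers of this bulky silyloxy-substituted mandelate, so that acylation is slow and the recovered alcohol is not enantiopure. The fallback sets out from 6. Dess–Martin periodinane (CH2Cl2, rt) oxidises the racemic alcohol to methyl 2-(3-methoxy-4-triisopropylsilyloxyphenyl)-2-oxoacetate F4. Enantioselective hydrogenation over cinchonidine-modified Pt/Al2O3 (H2, toluene/AcOH; Orito reaction, which delivers (R)-α-hydroxy esters with this modifier) comes back at 7 without the loss of half the material.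

Further compounds
F1 | step 12 | (2R,3S,4S)-4-(3,4-dimethoxybenzyl)-2-(3-methoxy-4-triisopropylsilyloxyphenyl)-3-[(triethylsilyloxy)methyl]tetrahydrofuran-3-ol | COc1cc([C@H]2OC[C@H](Cc3ccc(OC)c(OC)c3)[C@]2(O)CO[Si](CC)(CC)CC)ccc1O[Si](C(C)C)(C(C)C)C(C)C
F2 | step 12 | (2R,3S,4S)-4-(3,4-dimethoxybenzyl)-3-(hydroxymethyl)-2-(3-methoxy-4-triisopropylsilyloxyphenyl)tetrahydrofuran-3-ol | COc1cc([C@H]2OC[C@H](Cc3ccc(OC)c(OC)c3)[C@]2(O)CO)ccc1O[Si](C(C)C)(C(C)C)C(C)C
F3 | step 6 | methyl (R)-2-(allyloxy)-2-(3-methoxy-4-triisopropylsilyloxyphenyl)acetate | COc1cc([C@H](C(=O)OC)OCC=C)ccc1O[Si](C(C)C)(C(C)C)C(C)C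
F4 | step 5 | methyl 2-(3-methoxy-4-triisopropylsilyloxyphenyl)-2-oxoacetate | COc1cc(C(=O)C(=O)OC)ccc1O[Si](C(C)C)(C(C)C)C(C)C
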